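The data come from a simulation for substances that don't exist.

At the last reading of the ochre run, a closed stirred flask of starting material with reagent, after 15.0 d, the starting material stood at 20.3%, as it had within the scatter since 8.00 d. So 79.7% of it had reacted, against reagent charged at 84.0% of the starting material. The blue run, with reagent charged at 132% of the starting material, went lower, to 7.3%. I therefore took one reagent to be used per starting material.

the same everywhere: starting material 0.050 M
- ochre: reagent 0.042 M; temperature 30 °C; run made earlier
- blue: reagent 0.066 M; temperature 42 °C; run made earlier
- south-west: reagent 0.0300 M; temperature 50 °C; time 5.0 d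
- north: reagent 0.0300 M; at 35 °C until 25 h, from then on at 50 °C; time 5.0 d
- north-east: reagent 0.0300 M; temperature 35 °C; time 5.0 d

- ochre (time / d: target / %, starting material / %): 1.67: 54.5, 31.4; 3.00: 53.6, 24.8; 5.00: 47.2, 22.8; 8.00: 41.6, 20.5; 10.0: 40.4, 22.1; 15.0: 38.6, 20.3
- blue (time / d: target / %, starting material / %): 0.417: 49.0, 33.8; 0.625: 48.9, 26.8; 0.833: 47.6, 22.0; 1.25: 45.3, 17.9; 2.00: 39.5, 12.8; 3.00: 37.3, 10.2; 5.00: 34.6, 7.3

(readings scatter by 1 percentage point)

- the earlier runs were read with a standard deviation of 1 percentage point

* the best flask by amount of target, in percent of the starting material charged; "all alike" if 1.5 percentage points covers them all (south-west / north / north-east / all alike)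
* amount of target at the end, in percent of the starting material charged, south-west
* amount of target at the end, in percent of the starting material charged, north
* amount of target at the end, in percent of the starting material charged, north-east

For the new flasks the charge gives 0.600, the equivalents of reagent: c(reagent) over c(starting material), the part of the starting material that the reagent can carry over. Because this is less than one, reagent is the limiting reagent, and I expected the starting material to stall near 40.0%. Not all that reacts stays target: at the last ochre reading, target was a share of 0.484 of what had reacted. Multiplying the equivalents by this share, I reckoned 29.1% of target.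

Was one number enough? It holds neither time nor temperature, and the share moves: in the ochre run at 5.00 d it still read 0.611, higher than at the end. But the new flasks stand at 35 °C or hotter, above the 30 °C of ochre, so I kept that share for each. I committed to about 29.1% in each flask, within 1.5 points of one another, with north-east the likeliest to lie above.

The forecast, unlike my reckoning, set the flasks apart, with 25% in south-west, 27% in north, 33% in north-east and north-east the best, holding that "Target then erodes afterwards, faster when hot".

The flasks gave 30.8% in south-west, 31.1% in north and 31.3% in north-east: all alike.

    reagent + target → over-reaction product (k = 5.90 × 10⁻⁵ M⁻¹ s⁻¹, Ea = 62.0 kJ mol⁻¹)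
    target ⇌ isomer of the product (K = 0.960, k = 3.20 × 10⁻⁶ s⁻¹, Ea = 103 kJ mol⁻¹, ΔH = −7.00 kJ mol⁻¹)
    starting material + reagent → target, rate k3*[starting material]^2*[reagent]^0.5 (k = 0.00340 M⁻¹·⁵ s⁻¹, Ea = 46.0 kJ mol⁻¹)
    (constants at 35 °C)

In north at its second temperature, target and isomer of the product relax by their reversible step with a half-life of 0.178 d, short against the 5.0 d of the run. At 5.00 d that flask held 31.1% of target and 26.3% of isomer of the product, with reagent at 0% of its own charge and starting material at 41%, against the 40.0% reckoned from the equivalents. The neighbour of north with 0.012 M of reagent has 0.240 equiv; equivalents times share gives 11.6% of target there, and it holds 12.9%.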